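**Retrosynthetic overview**
- Feature: the 2,2-disubstituted terminal oxirane. Its quaternary carbon carries arene carbon C6, the CH2O-tiglate arm, the ring oxygen and the ring CH2. This carbon is read as a ketone carbonyl carbon, and the ring CH2 as one added methylene.
- Endgame disconnections: the aryl angelate C(=O)–O bond (formed last, on the freed phenol), then the alkyl tiglate C(=O)–O bond, back to an O-allyl, O-silyl protected epoxy alcohol.
- Key disconnection: both bonds of the oxirane CH2 (to the quaternary carbon and to oxygen), back to the aryl silyloxymethyl ketone and dimethyloxosulfonium methylide under a chiral lanthanum–lithium binaphthoxide catalyst.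
- Ketone: the aryl–C(=O) bond, back to the aryllithium from brominated, allylated 4-methoxy-3-methylphenol and the Weinreb amide of O-silylated glycolic acid.
- Ring order: the benzene ring is bought. The oxirane is the only ring formed, together with the only stereocentre.

Key step: step 7

Assumption: the target needs ylide attack on the Re face of the aryl ketone (priorities O > CH2OTBS > aryl), and which binaphthol antipode gives this cannot be derived with certainty for a silyloxymethyl ketone. The one that gives (R)-13 is meant. A pilot run correlates the epoxy alcohol with material from the tartrate-controlled epoxidation described under the fallbacks.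

**Step 1**
Reactants: 1 4-methoxy-3-methylphenol
Product: 2 2-bromo-4-methoxy-5-methylphenol
Conditions: NBS (1.0 equiv), MeCN, 0 °C, dark
Reagents that add atoms: N-bromosuccinimide, O=C1CCC(=O)N1Br
Why: Electrophilic aromatic bromination in which the free hydroxyl is the strongest director, and of its two ortho positions the one para to the methyl group is doubly activated and open, whereas the other is squeezed between OH and CH3.

**Step 2**
Reactants: 2 2-bromo-4-methoxy-5-methylphenol
Product: 3 1-(allyloxy)-2-bromo-4-methoxy-5-methylbenzene
Conditions: allyl bromide, K2CO3, acetone, reflux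
Reagents that add atoms: allyl bromide, C=CCBr
Why: Williamson ether synthesis of the phenoxide with a reactive allylic halide, far below Claisen temperatures, giving a phenol protection that withstands organolithium, ylide and fluoride and can later be removed without acid or hydrogen.

**Step 3**
Reactants: 4 methyl glycolate
Product: 5 methyl 2-(tert-butyldimethylsilyloxy)acetate
Conditions: TBSCl, imidazole, CH2Cl2, 0 °C to rt
Reagents that add atoms: tert-butyldimethylsilyl chloride, C[Si](C)(Cl)C(C)(C)C
Why: Imidazole-promoted silylation of an unhindered primary alcohol, with the ester untouched.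

**Step 4**
Reactants: 5 methyl 2-(tert-butyldimethylsilyloxy)acetate
Product: 6 2-(tert-butyldimethylsilyloxy)-N-methoxy-N-methylacetamide
Conditions: MeNH(OMe)·HCl (1.5 equiv), iPrMgCl (3.0 equiv), THF, –20 to 0 °C
Reagents that add atoms: N,O-dimethylhydroxylamine hydrochloride, CNOC.Cl
Why: Weinreb amide formation by aminolysis of the ester with the magnesium amide made in the flask, which is fast at low temperature and leaves the silyl ether alone.

**Step 5**
Reactants: 3 1-(allyloxy)-2-bromo-4-methoxy-5-methylbenzene; 6 2-(tert-butyldimethylsilyloxy)-N-methoxy-N-methylacetamide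
Product: 9 1-[2-(allyloxy)-5-methoxy-4-methylphenyl]-2-(tert-butyldimethylsilyloxy)ethanone, via aryllithium 7 (not isolated), via lithium hemiaminal alkoxide 8 (not isolated)
Conditions: n-BuLi (1.05 equiv), THF, –78 °C, 20 min; then 6, –78 to –20 °C; aq. NH4Cl
Reagents that add atoms: none
Why: Bromine–lithium exchange at –78 °C outruns deprotonation of the allyl ether and 5-exo carbolithiation of its alkene, and the Weinreb ketone synthesis halts at chelated adduct 8, which collapses to the ketone only on quench, so no second addition occurs.

**Step 6**
Reactants: 10 trimethylsulfoxonium chloride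
Product: 11 dimethyloxosulfonium methylide (titrated stock solution in THF)
Conditions: NaH (0.95 equiv), THF, reflux; filtration through Celite under Ar
Reagents that add atoms: none
Why: Deprotonation of the sulfoxonium salt (Corey–Chaykovsky ylide formation), the chloride being chosen because NaCl is insoluble in THF and is filtered off, so that no foreign alkali salt reaches the lithium sites of the catalyst.

**Step 7**
Reactants: 9 1-[2-(allyloxy)-5-methoxy-4-methylphenyl]-2-(tert-butyldimethylsilyloxy)ethanone; 11 dimethyloxosulfonium methylide
Product: 13 (R)-2-[2-(allyloxy)-5-methoxy-4-methylphenyl]-2-[(tert-butyldimethylsilyloxy)methyl]oxirane, via betaine 12 (not isolated)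
Conditions: LaLi3[binaphthoxide]3 (5 mol %; from La(OiPr)3, BINOL, n-BuLi 1:3:3; BINOL enantiomer chosen for the configuration of 13), [2,4,6-(MeO)3C6H2]3P=O (5 mol %), MS 5 Å, 11 (1.2 equiv), THF, rt
Reagents that add atoms: none
Why: The trivalent lanthanum centre binds the carbonyl oxygen of 9 and a lithium binaphthoxide site holds the sulfoxonium oxygen of 11, so the ylide carbon adds to one carbonyl face to give betaine 12 (new bond from the quaternary carbon to the methylene carbon), whose alkoxide then expels dimethyl sulfoxide from that methylene carbon (new methylene–oxygen bond). The closest known reaction type is the catalytic asymmetric Corey–Chaykovsky epoxidation of aryl and alkyl methyl ketones with the same ylide, catalyst and phosphine oxide additive, which also takes ethyl and propyl ketones, though less selectively. The oxirane, the only ring made in the route, closes in the 3-exo-tet mode. Its quaternary carbon, the only stereocentre, is set in the addition step by the axially chiral binaphthoxide ligands (attack on the Re face of 9) and is not touched in the closure, which happens at the methylene carbon. The step needs enantioface selectivity, 1,2-addition ahead of enolisation and a halt at the oxirane: the flat ortho-alkoxyaryl group and the tetrahedral CH2OTBS arm give the catalyst two unlike flanks, the bulky silyl group keeps the α-oxygen from chelating the metals in a second binding mode, proton transfer to the ylide is reversible and unproductive, and only 1.2 equiv of ylide at room temperature leaves the slower ring expansion to the oxetane behind.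

**Step 8**
Reactants: 13 (R)-2-[2-(allyloxy)-5-methoxy-4-methylphenyl]-2-[(tert-butyldimethylsilyloxy)methyl]oxirane
Product: 14 {(S)-2-[2-(allyloxy)-5-methoxy-4-methylphenyl]oxiran-2-yl}methanol (same spatial arrangement; the descriptor changes by priority only)
Conditions: Bu4NF (1.1 equiv), THF, 0 °C; water
Reagents that add atoms: none
Why: Fluoride-driven desilylation under acid-free conditions that spare the benzylic oxirane, and a Payne rearrangement of the transient alkoxide is harmless because inversion at the quaternary carbon goes along with exchange of the two CH2O arms and returns the same enantiomer.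

**Step 9**
Reactants: 14 {(S)-2-[2-(allyloxy)-5-methoxy-4-methylphenyl]oxiran-2-yl}methanol; 15 tiglic acid
Product: 16 {(R)-2-[2-(allyloxy)-5-methoxy-4-methylphenyl]oxiran-2-yl}methyl (E)-2-methylbut-2-enoate
Conditions: 15 (1.2 equiv), DCC (1.3 equiv), DMAP (0.1 equiv), CH2Cl2, 0 °C to rt
Reagents that add atoms: none
Why: Steglich esterification of a primary alcohol, free of halide and strong acid that could open the oxirane and free of amine-induced vinylketene deconjugation, while DMAP cannot harm the tiglate because E is the stable geometry.

**Step 10**
Reactants: 17 angelic acid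
Product: 18 angelic anhydride, (Z,Z)-2-methylbut-2-enoic anhydride
Conditions: 17 (2.0 equiv), DCC (1.0 equiv), CH2Cl2, 0 °C to rt; filtration
Reagents that add atoms: none
Why: Carbodiimide dehydration of two acid molecules to the symmetric anhydride, without nucleophilic catalyst, halide or heat, which are the channels through which the Z acyl unit isomerises.

**Step 11**
Reactants: 16 {(R)-2-[2-(allyloxy)-5-methoxy-4-methylphenyl]oxiran-2-yl}methyl (E)-2-methylbut-2-enoate
Product: 19 [(R)-2-(2-hydroxy-5-methoxy-4-methylphenyl)oxiran-2-yl]methyl (E)-2-methylbut-2-enoate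
Conditions: Pd(PPh3)4 (5 mol %), morpholine (2 equiv), degassed THF, rt; short pad of neutral alumina, used at once
Reagents that add atoms: none
Why: Tsuji–Trost-type deallylation in which zerovalent palladium ionises only the allyl aryl ether (phenoxide as leaving group) and morpholine traps the π-allyl complex, the tiglate being on a non-allylic carbon and the oxirane not being vinylic.

**Step 12**
Reactants: 19 [(R)-2-(2-hydroxy-5-methoxy-4-methylphenyl)oxiran-2-yl]methyl (E)-2-methylbut-2-enoate; 18 angelic anhydride
Product: 20 4-methoxy-5-methyl-2-[(R)-2-{[(E)-2-methylbut-2-enoyloxy]methyl}oxiran-2-yl]phenyl (Z)-2-methylbut-2-enoate (target)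
Conditions: 18 (1.5 equiv), then Cs2CO3 (1.5 equiv), MeCN, 0 °C
Reagents that add atoms: none
Why: Base-mediated O-acylation of a phenol with a preformed anhydride (stereoconservative angeloylation), in which no nucleophilic catalyst is present to add reversibly to the Z enoyl unit, the base is added last so that the phenoxide is acylated as it forms, and the stereocentre is not involved.

**Compound list**
1 | 4-methoxy-3-methylphenol | Cc1cc(O)ccc1OC | starting material
2 | 2-bromo-4-methoxy-5-methylphenol | Oc1cc(C)c(OC)cc1Br | intermediate
3 | 1-(allyloxy)-2-bromo-4-methoxy-5-methylbenzene | C=CCOc1cc(C)c(OC)cc1Br | intermediate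
4 | methyl glycolate | COC(=O)CO | starting material
5 | methyl 2-(tert-butyldimethylsilyloxy)acetate | COC(=O)CO[Si](C)(C)C(C)(C)C | intermediate
6 | 2-(tert-butyldimethylsilyloxy)-N-methoxy-N-methylacetamide | CON(C)C(=O)CO[Si](C)(C)C(C)(C)C | intermediate
7 | [2-(allyloxy)-5-methoxy-4-methylphenyl]lithium (not isolated) | C=CCOc1cc(C)c(OC)cc1[Li] | intermediate
8 | lithium hemiaminal alkoxide from 7 and 6 (not isolated) | C=CCOc1cc(C)c(OC)cc1C([O-])(CO[Si](C)(C)C(C)(C)C)N(C)OC.[Li+] | intermediate
9 | 1-[2-(allyloxy)-5-methoxy-4-methylphenyl]-2-(tert-butyldimethylsilyloxy)ethanone | C=CCOc1cc(C)c(OC)cc1C(=O)CO[Si](C)(C)C(C)(C)C | intermediate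
10 | trimethylsulfoxonium chloride | C[S+](C)(C)=O.[Cl-] | starting material
11 | dimethyloxosulfonium methylide | [CH2-][S+](C)(C)=O | intermediate
12 | (S)-betaine from 9 and 11 (not isolated) | C=CCOc1cc(C)c(OC)cc1[C@]([O-])(CO[Si](C)(C)C(C)(C)C)C[S+](C)(C)=O | intermediate
13 | (R)-2-[2-(allyloxy)-5-methoxy-4-methylphenyl]-2-[(tert-butyldimethylsilyloxy)methyl]oxirane | C=CCOc1cc(C)c(OC)cc1[C@]1(CO[Si](C)(C)C(C)(C)C)CO1 | intermediate
14 | {(S)-2-[2-(allyloxy)-5-methoxy-4-methylphenyl]oxiran-2-yl}methanol | C=CCOc1cc(C)c(OC)cc1[C@]1(CO)CO1 | intermediate
15 | tiglic acid, (E)-2-methylbut-2-enoic acid | C/C=C(\C)C(=O)O | starting material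
16 | {(R)-2-[2-(allyloxy)-5-methoxy-4-methylphenyl]oxiran-2-yl}methyl tiglate | C=CCOc1cc(C)c(OC)cc1[C@]1(COC(=O)/C(C)=C/C)CO1 | intermediate
17 | angelic acid, (Z)-2-methylbut-2-enoic acid | C/C=C(/C)C(=O)O | starting material
18 | angelic anhydride | C/C=C(/C)C(=O)OC(=O)/C(C)=C\C | intermediate
19 | [(R)-2-(2-hydroxy-5-methoxy-4-methylphenyl)oxiran-2-yl]methyl tiglate | Oc1cc(C)c(OC)cc1[C@]1(COC(=O)/C(C)=C/C)CO1 | intermediate
20 | 4-methoxy-5-methyl-2-[(R)-2-(tigloyloxymethyl)oxiran-2-yl]phenyl angelate | C/C=C(/C)C(=O)Oc1cc(C)c(OC)cc1[C@]1(COC(=O)/C(C)=C/C)CO1 | target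

**Step count**
Total: 12 steps. Longest linear sequence: 8 steps (1 → 2 → 3 → 9 → 13 → 14 → 16 → 19 → 20; the branch from 4 is equally long).

**Steps most likely to fail**

Step 7. Facial selectivity may erode, because the CH2OTBS arm is larger than the methyl group for which the catalyst pocket works best. Turnover of an ortho-substituted aryl ketone may also be slow.
- The fallback sets out from 9 and comes back at 14. It delivers the oxirane oxygen to an alkene instead of a methylene to a ketone.
- Wittig methylenation of 9 (Ph3PCH3Br, KOtBu, THF, 0 °C to rt) should give the 2-arylallyl silyl ether F1.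
- Bu4NF in THF should then free the 2-arylprop-2-en-1-ol F2.
- Katsuki–Sharpless epoxidation of F2 (Ti(OiPr)4, L-(+)-diisopropyl tartrate, t-BuOOH, MS 4 Å, CH2Cl2, –20 °C) should give 14.
- L-(+)-Tartrate delivers oxygen with the topology of the (S)-glycidol series. With the aryl group in the place of hydrogen, that is (S)-14.
- The alkene of the aryl allyl ether has no directing hydroxyl and stays untouched.

Step 11. The oxirane may be lost once the ortho phenol is free. Hydrogen bonding from the OH, or electron push from the phenoxide, can open the benzylic C–O bond during reaction or handling.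
- The fallback sets out from 16 and comes back at 20. It never liberates the phenol.
- Palladium-catalysed hydrostannolysis (Pd(PPh3)4 cat., Bu3SnH added slowly, CH2Cl2, rt) transfers hydride to the π-allyl complex.
- This leaves the oxygen as the covalent tributylstannyl aryl ether F3.
- Anhydride 18 is then added to the same flask and acylates the Sn–O bond directly to 20.

Step 12. The angeloyl unit may isomerise from Z to E during acyl transfer, made worse by slow acylation of a hindered phenol.
- The fallback sets out from 19 and comes back at 20. It builds the Z alkene on the aryl ester instead of transferring it.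
- Carbodiimide coupling of 19 with 2-[bis(2,2,2-trifluoroethoxy)phosphoryl]propanoic acid (DCC, DMAP cat., CH2Cl2, 0 °C) should give the aryl phosphonopropanoate F4.
- Still–Gennari olefination of F4 (KN(SiMe3)2, 18-crown-6, THF, –78 °C, then acetaldehyde) should close the sequence with kinetic Z selectivity to give 20.

**Further compounds**
F1 | step 7 | {2-[2-(allyloxy)-5-methoxy-4-methylphenyl]allyloxy}(tert-butyl)dimethylsilane | C=CCOc1cc(C)c(OC)cc1C(=C)CO[Si](C)(C)C(C)(C)C
F2 | step 7 | 2-[2-(allyloxy)-5-methoxy-4-methylphenyl]prop-2-en-1-ol | C=CCOc1cc(C)c(OC)cc1C(=C)CO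
F3 | step 11 | [(R)-2-{5-methoxy-4-methyl-2-[(tributylstannyl)oxy]phenyl}oxiran-2-yl]methyl tiglate | CCCC[Sn](CCCC)(CCCC)Oc1cc(C)c(OC)cc1[C@]1(COC(=O)/C(C)=C/C)CO1
F4 | step 12 | 4-methoxy-5-methyl-2-[(R)-2-(tigloyloxymethyl)oxiran-2-yl]phenyl 2-[bis(2,2,2-trifluoroethoxy)phosphoryl]propanoate (epimers at the α-carbon) | CC(C(=O)Oc1cc(C)c(OC)cc1[C@]1(COC(=O)/C(C)=C/C)CO1)P(=O)(OCC(F)(F)F)OCC(F)(F)F
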